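Cuts: C3–C1′ (Suzuki coupling); the methyl ester back to a C6–O–C(=O) β-lactone; C5–OH (enolate hydroxylation); C5–C6 together with the lactone C–O bond (aldol lactonisation); then C5–CO2 and C7–C7a.
Feature: on ring B (C4a, C5, C6, C7, C7a) the C6 hydroxyl and the C5 ester carbon share one face, which is a ring-fused β-lactone in opened form. C5 is α to that carbonyl, sits on C4a (the 4-position of pyridine ring A) and lies next to the C6/C7 1,2-dicarbonyl.
Forward: ring A is bought. Grignard acylation (C7a–C7) and lateral acylation of the methyl group lead to the keto acid. One operation closes ring B and the temporary oxetanone ring C, ring C is opened after the C5 oxidation, and the dienyl chain is joined last.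
Stereochemistry: C5 comes from the chiral isothiourea, C6 from the cis fusion that ring C demands, and the C5 hydroxyl from retentive attack on the convex face. C5′ comes from (S)-2-methylbutan-1-ol, and the two E alkenes from Wittig and boron–Wittig olefinations.

Key step: step 5

Assumption: the accepted picture of isothiourea-bound Z-enolates (O···S contact, phenyl group covering one face) assigns the (R)-catalyst to the (5S,6S) β-lactone; the sense is to be checked on that lactone, and the equally available (S)-catalyst is used if the check demands it.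

Step 1
Reactants: 1 methyl 2,2-dimethoxypropanoate
Product: 2 N,2,2-trimethoxy-N-methylpropanamide
Conditions: MeNH(OMe)·HCl (1.5 equiv), i-PrMgCl (3 equiv), THF, −20 → 0 °C; aq NH4Cl
Reagents that add atoms: N,O-dimethylhydroxylamine hydrochloride, CNOC.Cl
Why: Aminolysis of an ester by the chloromagnesium amide of N,O-dimethylhydroxylamine (Weinreb amide synthesis) works on hindered, α-oxygenated esters, and the ketal is inert to the basic medium.

Step 2
Reactants: 3 5-bromo-2-chloro-4-methylpyridine; 2 N,2,2-trimethoxy-N-methylpropanamide
Product: 5 1-(6-chloro-4-methylpyridin-3-yl)-2,2-dimethoxypropan-1-one, via pyridylmagnesium chloride 4 (not isolated)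
Conditions: i-PrMgCl·LiCl (1.1 equiv), THF, −15 °C, 1 h; then 2 (1.2 equiv), −15 °C → rt; aq NH4Cl
Reagents that add atoms: none
Why: Bromine–magnesium exchange takes the C–Br bond and leaves the C–Cl bond and the methyl protons alone, and the Weinreb ketone synthesis stops at the ketone because the N-methoxy amide adduct collapses only on work-up.

Step 3
Reactants: 5 1-(6-chloro-4-methylpyridin-3-yl)-2,2-dimethoxypropan-1-one
Product: 7 tert-butyl 2-[2-chloro-5-(2,2-dimethoxypropanoyl)pyridin-4-yl]acetate, via lithiated picoline 6 (not isolated)
Conditions: LiN(SiMe3)2 (2.2 equiv), THF, −78 °C, 30 min; Boc2O (1.1 equiv), −78 → −20 °C; aq NH4Cl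
Reagents that add atoms: di-tert-butyl dicarbonate, CC(C)(C)OC(=O)OC(=O)OC(C)(C)C
Why: Lateral lithiation and Claisen-type C-acylation: the methyl protons are activated through the ring nitrogen (4-position) and the ortho ketone, which has no α-hydrogen of its own, the silylamide carries no β-hydride that could reduce that ketone, and the second equivalent of base takes up the more acidic proton of the new ester so that acylation stops after one carboxyl group.

Step 4
Reactants: 7 tert-butyl 2-[2-chloro-5-(2,2-dimethoxypropanoyl)pyridin-4-yl]acetate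
Product: 8 2-[2-chloro-5-(2-oxopropanoyl)pyridin-4-yl]acetic acid
Conditions: CF3CO2H–CH2Cl2–H2O (10:10:1), 0 °C → rt; evaporation with toluene below 30 °C, used without storage
Reagents that add atoms: water, O
Why: Acidolysis of the tert-butyl ester and acid-catalysed hydrolysis of the α-keto ketal free the acid and the C6 ketone in one base-free operation, in which the CH2 group has no enolate available for a premature aldol reaction, while the 2-chloro substituent keeps the nitrogen too weakly basic for the zwitterion through which pyridylacetic acids lose CO2.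

Step 5
Reactants: 8 2-[2-chloro-5-(2-oxopropanoyl)pyridin-4-yl]acetic acid
Product: 10 (5S,6S)-3-chloro-6-hydroxy-6-methyl-7-oxo-6,7-dihydro-5H-cyclopenta[c]pyridine-5-carboxylic acid β-lactone (cis-fused tricycle; H at C5), via mixed pivalic anhydride 9 (not isolated)
Conditions: t-BuCOCl (1.05 equiv), i-Pr2NEt (1.05 equiv), CH2Cl2, −10 °C, 30 min; then (R)-2-phenyl-2,3-dihydroimidazo[2,1-b]benzothiazole (10 mol %), i-Pr2NEt (1.1 equiv, added over 4 h), −40 °C
Reagents that add atoms: none
Why: The sp2 nitrogen of the isothiourea takes the less hindered acyl group of 9, and the resulting acylammonium pivalate loses its doubly activated C5–H to pivalate or i-Pr2NEt to give a Z-ammonium enolate held flat by a 1,5 O···S contact. C5 adds to the C6 carbonyl in a 5-(enolexo)-exo-trig aldol closure of ring B, and the C6 alkoxide then attacks the acylammonium carbonyl in a 4-exo-trig closure that forms ring C and frees the catalyst. The closest known reaction types are the nucleophile-catalysed aldol lactonisation of 6-oxo acids to cyclopentane-fused β-lactones with isothiourea or cinchona catalysts, and the generation of ammonium enolates from arylacetic acids with pivaloyl chloride. C5 is set by the catalyst, whose pseudo-axial phenyl group covers one enolate face, and C6 is set relative to C5 by ring C, because only the aldolate with oxygen cis to the acyl carbon can lactonise while the other one reverts by retro-aldol. Site selectivity comes from the substrate: attack at C7 would give a four-membered carbocycle, the aliphatic C6 carbonyl is the more electrophilic one, and C5–H, flanked by the acyl cation and pyridine C4, is far more acidic than the C6 methyl protons. The selectivity that needs protection is catalysed against uncatalysed enolisation of 9, which is served by leaving no free amine after the activation, by the low temperature and by the slow feed of the second equivalent of base.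

Step 6
Reactants: 10 (5S,6S)-tricyclic β-lactone with H at C5
Product: 12 (5R,6S)-3-chloro-5,6-dihydroxy-6-methyl-7-oxo-6,7-dihydro-5H-cyclopenta[c]pyridine-5-carboxylic acid 6-β-lactone (C5 hydroxyl on the convex face), via sodium enolate 11 (not isolated)
Conditions: NaN(SiMe3)2 (1.05 equiv), THF, −78 °C, 15 min; (±)-3-phenyl-2-(phenylsulfonyl)oxaziridine (1.3 equiv), −78 °C; AcOH, −78 °C
Reagents that add atoms: 3-phenyl-2-(phenylsulfonyl)oxaziridine, O=S(=O)(N1OC1c1ccccc1)c1ccccc1
Why: Proposed new method: C5–H is the only acidic proton of 10, and ring C holds the C6–O bond near the nodal plane of the carbanion orbital, which is why β-lactone enolates resist β-elimination. Electrophilic oxygen transfer from the N-sulfonyloxaziridine can reach C5 only on the convex face that hydrogen has left, since ring C must stay cis-fused to ring B, so the C5 hydroxyl should come out trans to the C6 oxygen. The closest known reaction types are the Davis oxidation of ester, larger-ring lactone and β-lactam enolates and the C-alkylation of β-lactone enolates; oxygen transfer to a ring-fusion β-lactone enolate has not been shown.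

Step 7
Reactants: 12 (5R,6S)-α-hydroxy β-lactone
Product: 13 methyl (5R,6S)-3-chloro-5,6-dihydroxy-6-methyl-7-oxo-6,7-dihydro-5H-cyclopenta[c]pyridine-5-carboxylate
Conditions: MeOH–CH2Cl2 (1:1), Et3N (0.2 equiv), 0 °C
Reagents that add atoms: methanol, CO
Why: Amine-catalysed alcoholysis of a strained β-lactone proceeds by acyl–oxygen cleavage, so the C5 and C6 configurations are kept and the C6 oxygen is released as the free hydroxyl cis to the new ester, while the catalytic weak base at 0 °C keeps alkoxide levels too low for retro-aldol cleavage.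

Step 8
Reactants: 14 (S)-2-methylbutan-1-ol
Product: 16 ethyl (2E,4S)-2,4-dimethylhex-2-enoate, via (S)-2-methylbutanal 15 (not isolated)
Conditions: TEMPO (1 mol %), KBr (10 mol %), NaOCl (1.1 equiv), NaHCO3 buffer, CH2Cl2–H2O, 0 °C; dried organic layer, then Ph3P=C(CH3)CO2Et (1.2 equiv), rt
Reagents that add atoms: ethyl 2-(triphenylphosphoranylidene)propanoate, CCOC(=O)C(C)=P(c1ccccc1)(c1ccccc1)c1ccccc1
Why: The TEMPO/NaOCl oxidation is the standard racemisation-free route to this α-branched aldehyde, and the Wittig reaction of the stabilised α-methyl ylide with the undistilled solution gives the E-trisubstituted enoate, the C4 stereocentre being taken unchanged from the chiral pool.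

Step 9
Reactants: 16 ethyl (2E,4S)-2,4-dimethylhex-2-enoate
Product: 17 (2E,4S)-2,4-dimethylhex-2-en-1-ol
Conditions: i-Bu2AlH (2.2 equiv), CH2Cl2, −78 °C; aq potassium sodium tartrate
Reagents that add atoms: none
Why: Two hydride transfers from i-Bu2AlH reduce the conjugated ester in 1,2-fashion to the allylic alcohol (ester reduction) without touching the alkene or the stereocentre.

Step 10
Reactants: 17 (2E,4S)-2,4-dimethylhex-2-en-1-ol
Product: 18 (2E,4S)-2,4-dimethylhex-2-enal
Conditions: MnO2 (activated, 15 equiv), CH2Cl2, rt
Reagents that add atoms: none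
Why: Heterogeneous allylic oxidation with MnO2 is neutral and stops at the enal, so neither the E geometry nor the γ-stereocentre is at risk.

Step 11
Reactants: 18 (2E,4S)-2,4-dimethylhex-2-enal
Product: 19 2-[(1E,3E,5S)-3,5-dimethylhepta-1,3-dien-1-yl]-4,4,5,5-tetramethyl-1,3,2-dioxaborolane
Conditions: CH2(Bpin)2 (1.2 equiv), lithium 2,2,6,6-tetramethylpiperidide (1.2 equiv), THF, 0 °C; then 18, −78 °C → rt; aq NH4Cl
Reagents that add atoms: bis(4,4,5,5-tetramethyl-1,3,2-dioxaborolan-2-yl)methane, CC1(C)OB(CB2OC(C)(C)C(C)(C)O2)OC1(C)C
Why: Boron–Wittig olefination: the lithiated geminal bis(boronate) adds 1,2 to the aldehyde at low temperature and syn elimination of the boron–oxygen pair gives the E-alkenyl boronate, the fast addition leaving no time for γ-deprotonation of the enal.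

Step 12
Reactants: 13 methyl (5R,6S)-3-chloro-5,6-dihydroxy-6-methyl-7-oxo-6,7-dihydro-5H-cyclopenta[c]pyridine-5-carboxylate; 19 dienyl pinacol boronate
Product: 20 methyl (5R,6S)-3-[(1E,3E,5S)-3,5-dimethylhepta-1,3-dien-1-yl]-5,6-dihydroxy-6-methyl-7-oxo-6,7-dihydro-5H-cyclopenta[c]pyridine-5-carboxylate
Conditions: Pd(OAc)2 (5 mol %), SPhos (10 mol %), K3PO4 (2 equiv), THF–H2O (10:1), 25–40 °C
Reagents that add atoms: none
Why: Suzuki–Miyaura coupling: the C3–Cl bond lies α to the ring nitrogen and para to the C7 ketone and therefore adds readily to zerovalent palladium carrying the electron-rich biarylphosphine near room temperature, transmetalation and reductive elimination keep the diene geometry, and no stereocentre takes part.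

Compound list
1 | methyl 2,2-dimethoxypropanoate | COC(=O)C(C)(OC)OC | starting material
2 | N,2,2-trimethoxy-N-methylpropanamide | CON(C)C(=O)C(C)(OC)OC | intermediate
3 | 5-bromo-2-chloro-4-methylpyridine | Cc1cc(Cl)ncc1Br | starting material
4 | (6-chloro-4-methylpyridin-3-yl)magnesium chloride (not isolated) | Cc1cc(Cl)ncc1[Mg]Cl | intermediate
5 | 1-(6-chloro-4-methylpyridin-3-yl)-2,2-dimethoxypropan-1-one | COC(C)(OC)C(=O)c1cnc(Cl)cc1C | intermediate
6 | [2-chloro-5-(2,2-dimethoxypropanoyl)pyridin-4-yl]methyllithium, drawn C-lithiated (not isolated) | [Li]Cc1cc(Cl)ncc1C(=O)C(C)(OC)OC | intermediate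
7 | tert-butyl 2-[2-chloro-5-(2,2-dimethoxypropanoyl)pyridin-4-yl]acetate | COC(C)(OC)C(=O)c1cnc(Cl)cc1CC(=O)OC(C)(C)C | intermediate
8 | 2-[2-chloro-5-(2-oxopropanoyl)pyridin-4-yl]acetic acid | CC(=O)C(=O)c1cnc(Cl)cc1CC(=O)O | intermediate
9 | 2-[2-chloro-5-(2-oxopropanoyl)pyridin-4-yl]acetic pivalic anhydride (not isolated) | CC(=O)C(=O)c1cnc(Cl)cc1CC(=O)OC(=O)C(C)(C)C | intermediate
10 | (5S,6S)-3-chloro-6-hydroxy-6-methyl-7-oxo-6,7-dihydro-5H-cyclopenta[c]pyridine-5-carboxylic acid β-lactone | Clc1cc2c(cn1)C(=O)[C@@]3(C)OC(=O)[C@@H]23 | intermediate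
11 | sodium enolate of 10, (6S) (not isolated) | Clc1cc2c(cn1)C(=O)[C@@]3(C)OC([O-])=C23.[Na+] | intermediate
12 | (5R,6S)-3-chloro-5,6-dihydroxy-6-methyl-7-oxo-6,7-dihydro-5H-cyclopenta[c]pyridine-5-carboxylic acid 6-β-lactone | Clc1cc2c(cn1)C(=O)[C@@]3(C)OC(=O)[C@@]23O | intermediate
13 | methyl (5R,6S)-3-chloro-5,6-dihydroxy-6-methyl-7-oxo-6,7-dihydro-5H-cyclopenta[c]pyridine-5-carboxylate | Clc1cc2c(cn1)C(=O)[C@@](C)(O)[C@@]2(O)C(=O)OC | intermediate
14 | (S)-2-methylbutan-1-ol | CC[C@H](C)CO | starting material
15 | (S)-2-methylbutanal (not isolated) | CC[C@H](C)C=O | intermediate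
16 | ethyl (2E,4S)-2,4-dimethylhex-2-enoate | CC[C@H](C)/C=C(C)/C(=O)OCC | intermediate
17 | (2E,4S)-2,4-dimethylhex-2-en-1-ol | CC[C@H](C)/C=C(C)/CO | intermediate
18 | (2E,4S)-2,4-dimethylhex-2-enal | CC[C@H](C)/C=C(C)/C=O | intermediate
19 | 2-[(1E,3E,5S)-3,5-dimethylhepta-1,3-dien-1-yl]-4,4,5,5-tetramethyl-1,3,2-dioxaborolane | CC[C@H](C)/C=C(C)/C=C/B1OC(C)(C)C(C)(C)O1 | intermediate
20 | methyl (5R,6S)-3-[(1E,3E,5S)-3,5-dimethylhepta-1,3-dien-1-yl]-5,6-dihydroxy-6-methyl-7-oxo-6,7-dihydro-5H-cyclopenta[c]pyridine-5-carboxylate | CC[C@H](C)/C=C(C)/C=C/c1cc2c(cn1)C(=O)[C@@](C)(O)[C@@]2(O)C(=O)OC | target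

Total step count: 12.
Longest linear sequence: 8 steps (steps 1–7 and 12, from 1). The side-chain branch from 14 has 5 steps (steps 8–12).

Steps most likely to fail

1. Step 6.
- What may go wrong: The ring-fusion carbanion cannot become fully planar, so deprotonation may be slow. Once formed, it may open ring C by loss of the C6 carboxylate oxygen, or add to the sulfonimine by-product instead of taking up oxygen.
- Fallback: This uses known chemistry, sets out from 10 and comes back at 13. Lactone 10 is opened with MeOH and catalytic Et3N as in step 7 to methyl (5S,6S)-3-chloro-6-hydroxy-6-methyl-7-oxo-6,7-dihydro-5H-cyclopenta[c]pyridine-5-carboxylate F1. Its tertiary C6 hydroxyl is silylated with Et3SiOTf and 2,6-lutidine in CH2Cl2 to the triethylsilyl ether F2. The ester enolate of F2 is planar and exocyclic to ring B. Davis oxidation of this enolate (KN(SiMe3)2, the same oxaziridine, THF, −78 °C) should take place anti to the bulky silyloxy group and give the C5 carbinol F3 with the two oxygens trans. HF·pyridine in THF removes the silyl group and gives 13.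

2. Step 5.
- What may go wrong: The amine base may enolise 9 without the catalyst, and aldol closure of that enolate would erode the enantiomeric purity.
- Fallback: This sets out from 8 and comes back at 10. The same activation is run with achiral 4-pyrrolidinopyridine as the nucleophile, so that catalysed and uncatalysed paths lead to the same racemic cis-fused lactone, ring C still enforcing the relative configuration. Preparative chromatography on a chiral stationary phase separates it into 10, which goes on, and the (5R,6R)-β-lactone F4, which is set aside.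

3. Step 12.
- What may go wrong: Alkoxide formation at C6 or C5 in the aqueous phosphate medium may start retro-aldol cleavage of the C5–C6 bond with loss of both ring stereocentres, or saponify the ester.
- Fallback: This is a base-free Stille coupling that sets out from 18 and 13 and comes back at 20. Enal 18 is treated with Bu3SnCHBr2, CrCl2 and LiI in THF–DMF (Takai–Hodgson type olefination) to give tributyl[(1E,3E,5S)-3,5-dimethylhepta-1,3-dien-1-yl]stannane F5. Stannane F5 is coupled with 13 under Pd(PPh3)4 in toluene at 90 °C without any base to give 20.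

Further compounds
F1 | step 6 | methyl (5S,6S)-3-chloro-6-hydroxy-6-methyl-7-oxo-6,7-dihydro-5H-cyclopenta[c]pyridine-5-carboxylate | Clc1cc2c(cn1)C(=O)[C@@](C)(O)[C@H]2C(=O)OC
F2 | step 6 | methyl (5S,6S)-3-chloro-6-methyl-7-oxo-6-(triethylsilyloxy)-6,7-dihydro-5H-cyclopenta[c]pyridine-5-carboxylate | Clc1cc2c(cn1)C(=O)[C@@](C)(O[Si](CC)(CC)CC)[C@H]2C(=O)OC
F3 | step 6 | methyl (5R,6S)-3-chloro-5-hydroxy-6-methyl-7-oxo-6-(triethylsilyloxy)-6,7-dihydro-5H-cyclopenta[c]pyridine-5-carboxylate | Clc1cc2c(cn1)C(=O)[C@@](C)(O[Si](CC)(CC)CC)[C@@]2(O)C(=O)OC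
F4 | step 5 | (5R,6R)-3-chloro-6-hydroxy-6-methyl-7-oxo-6,7-dihydro-5H-cyclopenta[c]pyridine-5-carboxylic acid β-lactone | Clc1cc2c(cn1)C(=O)[C@]3(C)OC(=O)[C@H]23
F5 | step 12 | tributyl[(1E,3E,5S)-3,5-dimethylhepta-1,3-dien-1-yl]stannane | CC[C@H](C)/C=C(C)/C=C/[Sn](CCCC)(CCCC)CCCC
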